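**Retrosynthetic overview**
- The three C‑allyl groups come last, from one thermal operation on a tris‑ether: two aryl 1,1‑dimethylallyl ethers give the 2′- and 5′-prenyl groups, and the 7‑O‑prenyl ether gives the C6 1,1‑dimethylallyl group (aromatic Claisen).
- The 7‑hydroxychroman is cut back to an acyclic δ‑hydroxy enynone: one base‑mediated operation closes the pyran ring (oxa‑Michael) and then the benzene A ring (6π‑electrocyclisation, loss of MeOH).
- The enynone comes from a silyl‑capped alkynol and a β‑methoxyacryloyl Weinreb amide.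
- The only stereocentre is set by catalytic asymmetric alkyl addition to the B‑ring aldehyde; its C–O bond is never broken afterwards.
- Ring order: B ring from the starting material, then pyran ring and A ring together in step 6.

Assumption: the (S)-ligand in step 3 is taken to give the (S)-carbinol, as in Ti–BINOLate alkylations of aryl aldehydes; aqueous work‑up is implied throughout.

**Step 1**
Reactants: 1 3,4-dihydroxybenzaldehyde; 2 3-chloro-3-methylbut-1-yne
Product: 3 3,4-bis[(2-methylbut-3-yn-2-yl)oxy]benzaldehyde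
Conditions: 2 (3 equiv), DBU (3 equiv), CuCl2·2H2O (1 mol%), MeCN, 0 °C → rt
Reagents that add atoms: none
Why: Cu‑catalysed propargylic O‑alkylation of phenols with a tertiary propargyl chloride etherifies both hydroxyls under mild base and leaves the aldehyde alone.

**Step 2**
Reactants: 3 3,4-bis[(2-methylbut-3-yn-2-yl)oxy]benzaldehyde
Product: 4 3,4-bis[(2-methylbut-3-en-2-yl)oxy]benzaldehyde
Conditions: H2 (1 atm), Lindlar catalyst, quinoline, EtOAc, rt
Reagents that add atoms: none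
Why: Lindlar semihydrogenation stops at the terminal alkenes and the poisoned catalyst does not reduce the aldehyde or cleave the ethers.

**Step 3**
Reactants: 4 3,4-bis[(2-methylbut-3-en-2-yl)oxy]benzaldehyde; 5 (5-chloropent-1-yn-1-yl)trimethylsilane
Product: 8 (1S)-1-{3,4-bis[(2-methylbut-3-en-2-yl)oxy]phenyl}-6-(trimethylsilyl)hex-5-yn-1-ol, via Grignard reagent 6 (not isolated), via alkyltitanium 7 (not isolated)
Conditions: 5, Mg, THF, 60 °C; Ti(OiPr)4, −78 °C; then 4, (S)-3-(3,5-diphenylphenyl)-H8-BINOL (2 mol%), Ti(OiPr)4, CH2Cl2, 0 °C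
Reagents that add atoms: none
Why: Catalytic enantioselective alkyl transfer from the alkyltitanium (made from the Grignard reagent) under a chiral titanium–BINOLate sets the (S)-carbinol by face‑selective addition to the aldehyde, which is the only stereocentre‑forming event of the route.

**Step 4**
Reactants: 9 methyl (2E)-3-methoxyprop-2-enoate; 10 N,O-dimethylhydroxylamine hydrochloride
Product: 12 (2E)-N,3-dimethoxy-N-methylprop-2-enamide, via magnesium amide 11 (not isolated)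
Conditions: i-PrMgCl (3 equiv), THF, −20 → 0 °C
Reagents that add atoms: none
Why: Weinreb amidation of the ester by the chloromagnesium amide is a hard acyl substitution at C=O and leaves the β‑methoxy enoate C=C in place.

**Step 5**
Reactants: 8 (1S)-1-{3,4-bis[(2-methylbut-3-en-2-yl)oxy]phenyl}-6-(trimethylsilyl)hex-5-yn-1-ol; 12 (2E)-N,3-dimethoxy-N-methylprop-2-enamide
Product: 14 (1E,9S)-9-{3,4-bis[(2-methylbut-3-en-2-yl)oxy]phenyl}-9-hydroxy-1-methoxynon-1-en-4-yn-3-one, via dilithio alkoxide acetylide 13 (not isolated)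
Conditions: MeLi·LiBr (2.2 equiv), THF, 0 °C → rt; then 12 (1.3 equiv), −78 → −10 °C; cold aq NH4Cl, used at once
Reagents that add atoms: none
Why: MeLi deprotonates the OH and cleaves the alkynyl–Si bond (desilylative lithiation), and the lithium acetylide is acylated by the Weinreb amide, whose chelated tetrahedral adduct prevents over‑addition and releases the ynone only on quench.

**Step 6 (key step)**
Reactants: 14 (1E,9S)-9-{3,4-bis[(2-methylbut-3-en-2-yl)oxy]phenyl}-9-hydroxy-1-methoxynon-1-en-4-yn-3-one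
Product: 16 (2S)-2-{3,4-bis[(2-methylbut-3-en-2-yl)oxy]phenyl}-3,4-dihydro-2H-chromen-7-ol, via oxa-Michael adduct 15 (not isolated)
Conditions: KOtBu (2.5 equiv), THF, −40 °C → rt; aq NH4Cl
Reagents that add atoms: none
Why: Proposed new method: the alkoxide adds 6‑exo‑dig to the ynone (oxa‑Michael, closing the pyran ring with the stereocentre's C–O bond untouched, so (S) is retained), further base removes the ring γ‑H to give a 3‑oxido‑hexatriene that undergoes 6π‑electrocyclisation onto the β‑methoxy enone terminus and then E1cB loss of methoxide and tautomerisation to the phenoxide (closing the benzene ring); the closest known reaction types are base‑mediated oxa‑Michael cyclisation of hydroxy ynones and oxyanion‑accelerated 6π‑electrocyclisation / Michael–elimination benzannulation of β‑alkoxy dienones.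

**Step 7**
Reactants: 16 (2S)-2-{3,4-bis[(2-methylbut-3-en-2-yl)oxy]phenyl}-3,4-dihydro-2H-chromen-7-ol; 17 1-bromo-3-methylbut-2-ene
Product: 18 (2S)-2-{3,4-bis[(2-methylbut-3-en-2-yl)oxy]phenyl}-7-[(3-methylbut-2-en-1-yl)oxy]-3,4-dihydro-2H-chromene
Conditions: K2CO3, acetone, 40 °C
Reagents that add atoms: none
Why: Williamson O‑alkylation (SN2) of the only free phenol with the primary allylic bromide.

**Step 8**
Reactants: 18 (2S)-2-{3,4-bis[(2-methylbut-3-en-2-yl)oxy]phenyl}-7-[(3-methylbut-2-en-1-yl)oxy]-3,4-dihydro-2H-chromene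
Product: 20 (2S)-2-[3,4-dihydroxy-2,5-bis(3-methylbut-2-en-1-yl)phenyl]-6-(2-methylbut-3-en-2-yl)-3,4-dihydro-2H-chromen-7-ol, via tris(trimethylsilyl) ether 19 (not isolated)
Conditions: BSA (6 equiv), PhNEt2, 185 °C, sealed tube, Ar; then MeOH, citric acid (cat.), rt
Reagents that add atoms: none
Why: Three aromatic Claisen ([3,3]) rearrangements, in which each 1,1‑dimethylallyl ether delivers a prenyl group to its only free ortho carbon (C2′, C5′) and the 7‑O‑prenyl ether delivers the 1,1‑dimethylallyl group to C6 (para to O1 and less hindered than C8, as for 4‑prenyloxy‑2‑alkoxyarenes), while in situ silylation of the liberated phenols suppresses abnormal Claisen, chroman formation and quinone‑methide opening at C2, so the stereocentre is not scrambled.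

**Compound list**
1 | 3,4-dihydroxybenzaldehyde | O=Cc1ccc(O)c(O)c1 | starting material
2 | 3-chloro-3-methylbut-1-yne | C#CC(C)(C)Cl | starting material
3 | 3,4-bis[(2-methylbut-3-yn-2-yl)oxy]benzaldehyde | O=Cc1ccc(OC(C)(C)C#C)c(OC(C)(C)C#C)c1 | intermediate
4 | 3,4-bis[(2-methylbut-3-en-2-yl)oxy]benzaldehyde | O=Cc1ccc(OC(C)(C)C=C)c(OC(C)(C)C=C)c1 | intermediate
5 | (5-chloropent-1-yn-1-yl)trimethylsilane | C[Si](C)(C)C#CCCCCl | starting material
6 | [5-(trimethylsilyl)pent-4-yn-1-yl]magnesium chloride | C[Si](C)(C)C#CCCC[Mg]Cl | intermediate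
7 | tri(propan-2-yloxy)[5-(trimethylsilyl)pent-4-yn-1-yl]titanium | CC(C)O[Ti](OC(C)C)(OC(C)C)CCCC#C[Si](C)(C)C | intermediate
8 | (1S)-1-{3,4-bis[(2-methylbut-3-en-2-yl)oxy]phenyl}-6-(trimethylsilyl)hex-5-yn-1-ol | C[Si](C)(C)C#CCCC[C@H](O)c1ccc(OC(C)(C)C=C)c(OC(C)(C)C=C)c1 | intermediate
9 | methyl (2E)-3-methoxyprop-2-enoate | CO/C=C/C(=O)OC | starting material
10 | N,O-dimethylhydroxylamine hydrochloride | CNOC.Cl | starting material
11 | chloromagnesium N-methoxy-N-methylamide | CON(C)[Mg]Cl | intermediate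
12 | (2E)-N,3-dimethoxy-N-methylprop-2-enamide | CO/C=C/C(=O)N(C)OC | intermediate
13 | lithium (1S)-1-{3,4-bis[(2-methylbut-3-en-2-yl)oxy]phenyl}-6-lithiohex-5-yn-1-olate | [Li]C#CCCC[C@H](O[Li])c1ccc(OC(C)(C)C=C)c(OC(C)(C)C=C)c1 | intermediate
14 | (1E,9S)-9-{3,4-bis[(2-methylbut-3-en-2-yl)oxy]phenyl}-9-hydroxy-1-methoxynon-1-en-4-yn-3-one | CO/C=C/C(=O)C#CCCC[C@H](O)c1ccc(OC(C)(C)C=C)c(OC(C)(C)C=C)c1 | intermediate
15 | (3E)-1-[(2E,6S)-6-{3,4-bis[(2-methylbut-3-en-2-yl)oxy]phenyl}oxan-2-ylidene]-4-methoxybut-3-en-2-one | CO/C=C/C(=O)/C=C1/O[C@H](c2ccc(OC(C)(C)C=C)c(OC(C)(C)C=C)c2)CCC1 | intermediate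
16 | (2S)-2-{3,4-bis[(2-methylbut-3-en-2-yl)oxy]phenyl}-3,4-dihydro-2H-chromen-7-ol | Oc1ccc2CC[C@H](Oc2c1)c1ccc(OC(C)(C)C=C)c(OC(C)(C)C=C)c1 | intermediate
17 | 1-bromo-3-methylbut-2-ene | CC(C)=CCBr | starting material
18 | (2S)-2-{3,4-bis[(2-methylbut-3-en-2-yl)oxy]phenyl}-7-[(3-methylbut-2-en-1-yl)oxy]-3,4-dihydro-2H-chromene | CC(C)=CCOc1ccc2CC[C@H](Oc2c1)c1ccc(OC(C)(C)C=C)c(OC(C)(C)C=C)c1 | intermediate
19 | {[(2S)-2-{2,5-bis(3-methylbut-2-en-1-yl)-3,4-bis[(trimethylsilyl)oxy]phenyl}-6-(2-methylbut-3-en-2-yl)-3,4-dihydro-2H-chromen-7-yl]oxy}trimethylsilane | C=CC(C)(C)c1cc2c(cc1O[Si](C)(C)C)O[C@H](c1cc(CC=C(C)C)c(O[Si](C)(C)C)c(O[Si](C)(C)C)c1CC=C(C)C)CC2 | intermediate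
20 | (2S)-2-[3,4-dihydroxy-2,5-bis(3-methylbut-2-en-1-yl)phenyl]-6-(2-methylbut-3-en-2-yl)-3,4-dihydro-2H-chromen-7-ol | C=CC(C)(C)c1cc2c(cc1O)O[C@H](c1cc(CC=C(C)C)c(O)c(O)c1CC=C(C)C)CC2 | target

**Total step count:** 8. **Longest linear sequence:** 7 (steps 1, 2, 3, 5, 6, 7, 8; step 4 is a one‑step side branch).

**Steps most likely to fail, with fallbacks**

Step 6 (the two‑ring cascade is unprecedented as a whole; γ‑deprotonation or the 6π closure may stall, or methoxide/alkoxide exchange may intrude). The fallback sets out from 4 and comes back at 18, building the chroman on a resorcinol‑derived ring instead of making the A ring de novo. Aldehyde 4 is treated with MeMgBr to give 1-{3,4-bis[(2-methylbut-3-en-2-yl)oxy]phenyl}ethan-1-ol F3, which Dess–Martin periodinane oxidises to 1-{3,4-bis[(2-methylbut-3-en-2-yl)oxy]phenyl}ethan-1-one F4. Claisen–Schmidt condensation (KOH, EtOH) of this ketone with 2-hydroxy-4-[(3-methylbut-2-en-1-yl)oxy]benzaldehyde F5 (from 2,4-dihydroxybenzaldehyde and 17, K2CO3, acetone) gives (2E)-1-{3,4-bis[(2-methylbut-3-en-2-yl)oxy]phenyl}-3-{2-hydroxy-4-[(3-methylbut-2-en-1-yl)oxy]phenyl}prop-2-en-1-one F6. Transfer hydrogenation of C=C and C=O with RuCl[(R,R)-TsDPEN](p-cymene), HCO2H–Et3N gives 2-[(3R)-3-{3,4-bis[(2-methylbut-3-en-2-yl)oxy]phenyl}-3-hydroxypropyl]-5-[(3-methylbut-2-en-1-yl)oxy]phenol F7, and Mitsunobu cyclisation (PPh3, DIAD, inversion) gives 18.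

Step 8 (C8 attack instead of C6, or erosion at C2 at 185 °C). The fallback sets out from 16 and comes back at 20, installing the C6 group by cross‑coupling instead of sigmatropy. Phenol 16 is iodinated (NIS, MeCN, −20 °C) to (2S)-2-{3,4-bis[(2-methylbut-3-en-2-yl)oxy]phenyl}-6-iodo-3,4-dihydro-2H-chromen-7-ol F8. A γ‑selective Pd‑catalysed Suzuki–Miyaura coupling with prenylboronic acid pinacol ester (biarylphosphine ligand, K3PO4, THF/H2O) gives (2S)-2-{3,4-bis[(2-methylbut-3-en-2-yl)oxy]phenyl}-6-(2-methylbut-3-en-2-yl)-3,4-dihydro-2H-chromen-7-ol F9. Only the two tertiary allyl ethers then need to rearrange (BSA, toluene, 110 °C; MeOH) to give 20.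

Step 3 (ee or yield of the catalytic alkyl transfer to an electron‑rich aldehyde). The fallback sets out from 4 and comes back at 8, setting the stereocentre by ketone reduction instead of C–C bond formation. Uncatalysed addition of Grignard reagent 6 to 4 gives rac-1-{3,4-bis[(2-methylbut-3-en-2-yl)oxy]phenyl}-6-(trimethylsilyl)hex-5-yn-1-ol F1. Dess–Martin oxidation gives 1-{3,4-bis[(2-methylbut-3-en-2-yl)oxy]phenyl}-6-(trimethylsilyl)hex-5-yn-1-one F2, and asymmetric transfer hydrogenation with RuCl[(S,S)-TsDPEN](p-cymene), HCO2H–Et3N (alkene‑tolerant) gives 8.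

**Further compounds**
F1 | step 3 | rac-1-{3,4-bis[(2-methylbut-3-en-2-yl)oxy]phenyl}-6-(trimethylsilyl)hex-5-yn-1-ol | C[Si](C)(C)C#CCCCC(O)c1ccc(OC(C)(C)C=C)c(OC(C)(C)C=C)c1
F2 | step 3 | 1-{3,4-bis[(2-methylbut-3-en-2-yl)oxy]phenyl}-6-(trimethylsilyl)hex-5-yn-1-one | C[Si](C)(C)C#CCCCC(=O)c1ccc(OC(C)(C)C=C)c(OC(C)(C)C=C)c1
F3 | step 6 | 1-{3,4-bis[(2-methylbut-3-en-2-yl)oxy]phenyl}ethan-1-ol | CC(O)c1ccc(OC(C)(C)C=C)c(OC(C)(C)C=C)c1
F4 | step 6 | 1-{3,4-bis[(2-methylbut-3-en-2-yl)oxy]phenyl}ethan-1-one | CC(=O)c1ccc(OC(C)(C)C=C)c(OC(C)(C)C=C)c1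
F5 | step 6 | 2-hydroxy-4-[(3-methylbut-2-en-1-yl)oxy]benzaldehyde | O=Cc1ccc(OCC=C(C)C)cc1O
F6 | step 6 | (2E)-1-{3,4-bis[(2-methylbut-3-en-2-yl)oxy]phenyl}-3-{2-hydroxy-4-[(3-methylbut-2-en-1-yl)oxy]phenyl}prop-2-en-1-one | O=C(/C=C/c1ccc(OCC=C(C)C)cc1O)c1ccc(OC(C)(C)C=C)c(OC(C)(C)C=C)c1
F7 | step 6 | 2-[(3R)-3-{3,4-bis[(2-methylbut-3-en-2-yl)oxy]phenyl}-3-hydroxypropyl]-5-[(3-methylbut-2-en-1-yl)oxy]phenol | O[C@H](CCc1ccc(OCC=C(C)C)cc1O)c1ccc(OC(C)(C)C=C)c(OC(C)(C)C=C)c1
F8 | step 8 | (2S)-2-{3,4-bis[(2-methylbut-3-en-2-yl)oxy]phenyl}-6-iodo-3,4-dihydro-2H-chromen-7-ol | Oc1cc2c(cc1I)CC[C@H](O2)c1ccc(OC(C)(C)C=C)c(OC(C)(C)C=C)c1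
F9 | step 8 | (2S)-2-{3,4-bis[(2-methylbut-3-en-2-yl)oxy]phenyl}-6-(2-methylbut-3-en-2-yl)-3,4-dihydro-2H-chromen-7-ol | Oc1cc2c(cc1C(C)(C)C=C)CC[C@H](O2)c1ccc(OC(C)(C)C=C)c(OC(C)(C)C=C)c1
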